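**Retrosynthetic overview**
- Target ⇐ acetylation, desilylation, Z‑selective enyne cross‑metathesis and Appel bromination (inversion at C13) of an 8‑allyl‑5,7‑dichloro‑oxocane carrying a (1S)‑1‑hydroxypropyl group.
- Oxocane ⇐ ring expansion of a 2,5‑trans tetrahydrofuran (ring A, O bridging C6/C9) bearing a (12S,13S)‑epoxide: the ring‑A oxygen opens the epoxide at C12, and chloride cuts the C9–O bond of the bicyclic oxonium ion.
- Ring A ⇐ double Shi epoxidation of an acyclic syn‑chlorohydrin (E,E)‑triene, then 5‑exo opening of the 9,10‑epoxide by the C6 hydroxyl.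
- Chlorohydrin ⇐ reagent‑controlled allylboration of an (S)‑α‑chloro dienal ⇐ organocatalytic α‑chlorination.
- Dienal ⇐ methyl pent‑4‑ynoate + (E)‑1‑bromopent‑2‑ene. Ring order: ring A first, the oxocane second (by expansion of ring A).

Assumption: chain atoms are called C1–C15 (C1 = terminal alkyne carbon), so the target is (3Z,6S,7S,9S,10S,12R,13R); (but‑3‑en‑1‑yn‑1‑yl)trimethylsilane, (−)‑B‑allyldiisopinocampheylborane and the L‑fructose‑derived Shi ketone are taken as purchasable.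

Step 1
Reactants: 1 methyl pent‑4‑ynoate + 2 (E)‑1‑bromopent‑2‑ene
Product: 4 methyl (4E,7E)‑deca‑4,7‑dienoate, via alkenyl‑Zr(Cp)2Cl complex 3 (not isolated)
Conditions: Cp2Zr(H)Cl (1.2 equiv), THF, rt; then 2, Pd(PPh3)4 (5 mol%), THF, rt
Reagents that add atoms: none
Why: Syn, anti‑Markovnikov hydrozirconation gives the (E)‑alkenylzirconium, and Pd‑catalysed alkenyl–allyl cross‑coupling (Negishi type) joins it to the less substituted allyl terminus with retention of both alkene geometries; no stereocentre is formed.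

Step 2
Reactants: 4 methyl (4E,7E)‑deca‑4,7‑dienoate
Product: 5 (4E,7E)‑deca‑4,7‑dienal
Conditions: i‑Bu2AlH (1.05 equiv), CH2Cl2, −78 °C; aq. KNaC4H4O6
Reagents that add atoms: none
Why: Partial ester reduction stops at the tetrahedral aluminium hemiacetal at −78 °C, which releases the aldehyde on work‑up.

Step 3
Reactants: 5 (4E,7E)‑deca‑4,7‑dienal
Product: 6 (2S,4E,7E)‑2‑chlorodeca‑4,7‑dienal
Conditions: NCS (1.1 equiv), trans‑2,5‑diphenylpyrrolidine (10 mol%, the antipode that gives the (S)‑chloride, (2R,5R) by the usual assignment), CH2Cl2, 0 °C to rt; pentane filtration, used at once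
Reagents that add atoms: N‑chlorosuccinimide, O=C1CCC(=O)N1Cl
Why: Organocatalytic asymmetric α‑chlorination through the enamine, whose shielded face forces NCS to deliver chlorine to give the (2S) centre; the isolated alkenes do not react with NCS here.

Step 4
Reactants: 6 (2S,4E,7E)‑2‑chlorodeca‑4,7‑dienal
Product: 7 (4S,5S,7E,10E)‑5‑chlorotrideca‑1,7,10‑trien‑4‑ol
Conditions: (−)‑Ipc2B(allyl) (1.5 equiv, salt‑free), Et2O, −100 to −78 °C; then H2O2, NaH2PO4/Na2HPO4 buffer (pH 7), MeOH, 0 °C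
Reagents that add atoms: (−)‑B‑allyldiisopinocampheylborane, C=CCB([C@@H]1C[C@@H]2C[C@H]([C@H]1C)C2(C)C)[C@@H]1C[C@@H]2C[C@H]([C@H]1C)C2(C)C
Why: Brown allylboration through a closed chair transition state, in which the (+)‑α‑pinene‑derived reagent fixes the aldehyde face to give the (4S) alcohol and overrides the weaker Cornforth (anti) bias of the α‑chloro aldehyde, so the syn‑chlorohydrin forms under reagent control.

Step 5
Reactants: 7 (4S,5S,7E,10E)‑5‑chlorotrideca‑1,7,10‑trien‑4‑ol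
Product: 9 (1S)‑1‑[(2R,4S,5S)‑4‑chloro‑5‑(prop‑2‑en‑1‑yl)oxolan‑2‑yl]‑2‑[(2S,3S)‑3‑ethyloxiran‑2‑yl]ethan‑1‑ol, via bis‑epoxy alcohol 8 (not isolated)
Conditions: L‑fructose‑derived Shi ketone (1.0 equiv), KHSO5 (as 2KHSO5·KHSO4·K2SO4), NaHCO3 buffer (pH 8), MeCN/CH2(OMe)2/H2O, 0 °C; then CSA (5 mol%), CH2Cl2, −20 °C
Reagents that add atoms: potassium peroxymonosulfate, [K+].[O-]S(=O)(=O)OO
Why: Shi asymmetric epoxidation converts both trans‑disubstituted alkenes into (S,S)‑epoxides from the same enantioface (the monosubstituted alkene is much slower, and pH 8 keeps the chlorohydrin from closing), and acid‑catalysed 5‑exo epoxide opening by the C4 hydroxyl then inverts the attacked carbon to give 2,5‑trans ring A with the (2R) ring carbon and the (1S) carbinol.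

Step 6
Reactants: 9 (1S)‑1‑[(2R,4S,5S)‑4‑chloro‑5‑(prop‑2‑en‑1‑yl)oxolan‑2‑yl]‑2‑[(2S,3S)‑3‑ethyloxiran‑2‑yl]ethan‑1‑ol
Product: 10 tert‑butyl({(1S)‑1‑[(2R,4S,5S)‑4‑chloro‑5‑(prop‑2‑en‑1‑yl)oxolan‑2‑yl]‑2‑[(2S,3S)‑3‑ethyloxiran‑2‑yl]ethyl}oxy)dimethylsilane
Conditions: TBSCl, imidazole, DMAP (cat.), DMF, rt
Reagents that add atoms: tert‑butyldimethylsilyl chloride, CC(C)(C)[Si](C)(C)Cl
Why: Standard silylation of the secondary alcohol, using the chloride and not the silyl triflate so the epoxide is untouched; the silyl ether, unlike an ester, cannot act as a neighbouring group at C9 in the next step.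

Step 7
Reactants: 10 tert‑butyl({(1S)‑1‑[(2R,4S,5S)‑4‑chloro‑5‑(prop‑2‑en‑1‑yl)oxolan‑2‑yl]‑2‑[(2S,3S)‑3‑ethyloxiran‑2‑yl]ethyl}oxy)dimethylsilane
Product: 13 (1S)‑1‑[(2R,4S,5S,7S,8S)‑4‑{[tert‑butyl(dimethyl)silyl]oxy}‑5,7‑dichloro‑8‑(prop‑2‑en‑1‑yl)oxocan‑2‑yl]propan‑1‑ol, via bicyclic oxonium triflate 11 (not isolated), via oxocane trimethylsilyl ether 12 (not isolated)
Conditions: TMSOTf (1.2 equiv), 2,6‑di‑tert‑butyl‑4‑methylpyridine, CH2Cl2, −78 °C; then Bu4NCl (3 equiv), −78 to −40 °C; then citric acid, MeOH, 0 °C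
Reagents that add atoms: tetrabutylammonium chloride, CCCC[N+](CCCC)(CCCC)CCCC.[Cl-]
Why: Proposed new method: O‑silylation of the epoxide lets the ring‑A oxygen open it 5‑exo and anti (inversion at C12, giving 12R) to form a cis‑fused 1‑oxoniabicyclo[3.3.0]octane, and chloride then attacks the ring‑fusion carbon C9 from the outer face with inversion (9R to 9S), cutting the shared C9–O bond so that ring A expands to the 2,8‑trans oxocane; C9 is expected to win because it sits at the exposed tip of the bicycle with both carbon substituents tied back, whereas C6 is flanked by the allyl group, the cis β‑chlorine and the endo C13 side chain and C12 is β‑branched, but this selectivity is untested; the closest known reactions are bromonium‑induced tetrahydrofuran‑to‑oxocane ring expansions ended by a tethered carbonate and the halide opening of Laurencia‑type trialkyloxonium ions.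

Step 8
Reactants: 13 (1S)‑1‑[(2R,4S,5S,7S,8S)‑4‑{[tert‑butyl(dimethyl)silyl]oxy}‑5,7‑dichloro‑8‑(prop‑2‑en‑1‑yl)oxocan‑2‑yl]propan‑1‑ol
Product: 14 {[(2R,4S,5S,7S,8S)‑2‑[(1R)‑1‑bromopropyl]‑5,7‑dichloro‑8‑(prop‑2‑en‑1‑yl)oxocan‑4‑yl]oxy}(tert‑butyl)dimethylsilane
Conditions: CBr4, P(n‑Oct)3, 1‑methylcyclohexene, toluene, 70 °C
Reagents that add atoms: carbon tetrabromide, BrC(Br)(Br)Br
Why: Appel bromination, in which bromide displaces the alkoxyphosphonium group by SN2 with inversion (1S to 1R) while the alkene additive scavenges HBr.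

Step 9
Reactants: 14 {[(2R,4S,5S,7S,8S)‑2‑[(1R)‑1‑bromopropyl]‑5,7‑dichloro‑8‑(prop‑2‑en‑1‑yl)oxocan‑4‑yl]oxy}(tert‑butyl)dimethylsilane + 15 (but‑3‑en‑1‑yn‑1‑yl)trimethylsilane
Product: 16 tert‑butyl({(2R,4S,5S,7S,8S)‑2‑[(1R)‑1‑bromopropyl]‑5,7‑dichloro‑8‑[(2Z)‑5‑(trimethylsilyl)pent‑2‑en‑4‑yn‑1‑yl]oxocan‑4‑yl}oxy)dimethylsilane
Conditions: second‑generation Grubbs catalyst (10 mol%), 15 (4 equiv), CH2Cl2, 40 °C
Reagents that add atoms: none
Why: Olefin cross‑metathesis of the terminal alkene with a conjugated enyne, a pairing known to favour the (Z)‑1,3‑enyne, driven by loss of ethene; no stereocentre is touched.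

Step 10
Reactants: 16 tert‑butyl({(2R,4S,5S,7S,8S)‑2‑[(1R)‑1‑bromopropyl]‑5,7‑dichloro‑8‑[(2Z)‑5‑(trimethylsilyl)pent‑2‑en‑4‑yn‑1‑yl]oxocan‑4‑yl}oxy)dimethylsilane
Product: 17 (2R,4S,5S,7S,8S)‑2‑[(1R)‑1‑bromopropyl]‑5,7‑dichloro‑8‑[(2Z)‑pent‑2‑en‑4‑yn‑1‑yl]oxocan‑4‑ol
Conditions: Bu4NF (3 equiv), AcOH (3 equiv), THF, 0 °C to rt
Reagents that add atoms: none
Why: Fluoride‑mediated desilylation removes both the alkynyl silane and the silyl ether, with acetic acid buffering the medium so the secondary halides do not eliminate.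

Step 11
Reactants: 17 (2R,4S,5S,7S,8S)‑2‑[(1R)‑1‑bromopropyl]‑5,7‑dichloro‑8‑[(2Z)‑pent‑2‑en‑4‑yn‑1‑yl]oxocan‑4‑ol
Product: 18 (2R,4S,5S,7S,8S)‑2‑[(1R)‑1‑bromopropyl]‑5,7‑dichloro‑8‑[(2Z)‑pent‑2‑en‑4‑yn‑1‑yl]oxocan‑4‑yl acetate
Conditions: Ac2O, pyridine, DMAP (cat.), CH2Cl2, 0 °C to rt
Reagents that add atoms: acetic anhydride, CC(=O)OC(C)=O
Why: DMAP‑catalysed O‑acylation of the secondary alcohol with retention at the carbinol carbon.

**Compound list**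
1 | methyl pent‑4‑ynoate | COC(=O)CCC#C | starting material
2 | (E)‑1‑bromopent‑2‑ene | CC/C=C/CBr | starting material
3 | chlorobis(cyclopentadienyl)[(1E)‑5‑methoxy‑5‑oxopent‑1‑en‑1‑yl]zirconium (not isolated) | COC(=O)CC/C=C/[Zr](Cl)(C1C=CC=C1)C1C=CC=C1 | intermediate
4 | methyl (4E,7E)‑deca‑4,7‑dienoate | CC/C=C/C/C=C/CCC(=O)OC | intermediate
5 | (4E,7E)‑deca‑4,7‑dienal | CC/C=C/C/C=C/CCC=O | intermediate
6 | (2S,4E,7E)‑2‑chlorodeca‑4,7‑dienal | CC/C=C/C/C=C/C[C@H](Cl)C=O | intermediate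
7 | (4S,5S,7E,10E)‑5‑chlorotrideca‑1,7,10‑trien‑4‑ol | C=CC[C@H](O)[C@@H](Cl)C/C=C/C/C=C/CC | intermediate
8 | (4S,5S)‑5‑chloro‑6‑[(2S,3S)‑3‑{[(2S,3S)‑3‑ethyloxiran‑2‑yl]methyl}oxiran‑2‑yl]hex‑1‑en‑4‑ol (not isolated) | C=CC[C@H](O)[C@@H](Cl)C[C@@H]1O[C@H]1C[C@@H]1O[C@H]1CC | intermediate
9 | (1S)‑1‑[(2R,4S,5S)‑4‑chloro‑5‑(prop‑2‑en‑1‑yl)oxolan‑2‑yl]‑2‑[(2S,3S)‑3‑ethyloxiran‑2‑yl]ethan‑1‑ol | C=CC[C@@H]1O[C@H](C[C@@H]1Cl)[C@@H](O)C[C@@H]2O[C@H]2CC | intermediate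
10 | tert‑butyl({(1S)‑1‑[(2R,4S,5S)‑4‑chloro‑5‑(prop‑2‑en‑1‑yl)oxolan‑2‑yl]‑2‑[(2S,3S)‑3‑ethyloxiran‑2‑yl]ethyl}oxy)dimethylsilane | C=CC[C@@H]1O[C@H](C[C@@H]1Cl)[C@@H](O[Si](C)(C)C(C)(C)C)C[C@@H]2O[C@H]2CC | intermediate
11 | cis‑fused 1‑oxoniabicyclo[3.3.0]octane triflate, O+ bonded to C6, C9 and C12 (6S,7S,9R,10S,12R,13S; 10‑OTBS, 13‑OTMS) (not isolated) | C=CC[C@H]1[C@@H](Cl)C[C@@H]2[C@@H](O[Si](C)(C)C(C)(C)C)C[C@@H]([O+]12)[C@@H](O[Si](C)(C)C)CC.[O-]S(=O)(=O)C(F)(F)F | intermediate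
12 | tert‑butyl({(2R,4S,5S,7S,8S)‑5,7‑dichloro‑8‑(prop‑2‑en‑1‑yl)‑2‑{(1S)‑1‑[(trimethylsilyl)oxy]propyl}oxocan‑4‑yl}oxy)dimethylsilane (not isolated) | C=CC[C@@H]1O[C@@H]([C@@H](O[Si](C)(C)C)CC)C[C@H](O[Si](C)(C)C(C)(C)C)[C@@H](Cl)C[C@@H]1Cl | intermediate
13 | (1S)‑1‑[(2R,4S,5S,7S,8S)‑4‑{[tert‑butyl(dimethyl)silyl]oxy}‑5,7‑dichloro‑8‑(prop‑2‑en‑1‑yl)oxocan‑2‑yl]propan‑1‑ol | C=CC[C@@H]1O[C@@H]([C@@H](O)CC)C[C@H](O[Si](C)(C)C(C)(C)C)[C@@H](Cl)C[C@@H]1Cl | intermediate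
14 | {[(2R,4S,5S,7S,8S)‑2‑[(1R)‑1‑bromopropyl]‑5,7‑dichloro‑8‑(prop‑2‑en‑1‑yl)oxocan‑4‑yl]oxy}(tert‑butyl)dimethylsilane | C=CC[C@@H]1O[C@@H]([C@H](Br)CC)C[C@H](O[Si](C)(C)C(C)(C)C)[C@@H](Cl)C[C@@H]1Cl | intermediate
15 | (but‑3‑en‑1‑yn‑1‑yl)trimethylsilane | C=CC#C[Si](C)(C)C | starting material
16 | tert‑butyl({(2R,4S,5S,7S,8S)‑2‑[(1R)‑1‑bromopropyl]‑5,7‑dichloro‑8‑[(2Z)‑5‑(trimethylsilyl)pent‑2‑en‑4‑yn‑1‑yl]oxocan‑4‑yl}oxy)dimethylsilane | C[Si](C)(C)C#C/C=C\C[C@@H]1O[C@@H]([C@H](Br)CC)C[C@H](O[Si](C)(C)C(C)(C)C)[C@@H](Cl)C[C@@H]1Cl | intermediate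
17 | (2R,4S,5S,7S,8S)‑2‑[(1R)‑1‑bromopropyl]‑5,7‑dichloro‑8‑[(2Z)‑pent‑2‑en‑4‑yn‑1‑yl]oxocan‑4‑ol | C#C/C=C\C[C@@H]1O[C@@H]([C@H](Br)CC)C[C@H](O)[C@@H](Cl)C[C@@H]1Cl | intermediate
18 | (2R,4S,5S,7S,8S)‑2‑[(1R)‑1‑bromopropyl]‑5,7‑dichloro‑8‑[(2Z)‑pent‑2‑en‑4‑yn‑1‑yl]oxocan‑4‑yl acetate | C#C/C=C\C[C@@H]1O[C@@H]([C@H](Br)CC)C[C@H](OC(C)=O)[C@@H](Cl)C[C@@H]1Cl | target

**Step count and risks**
Total steps: 11. Longest linear sequence: 11 steps (1 to 18).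

The three steps most likely to fail:

Step 7 (the proposed new ring expansion; the risk is chloride opening of ion 11 at C6 or C12 instead of C9). The fallback sets out from 10 and gives up the one‑pot cascade for a separate‑and‑return scheme built on known reactions. The quench is worked up without methanolysis, and oxocane silyl ether 12 is separated by chromatography and cleaved to 13. The two off‑path chlorides are the ring‑switched tetrahydrofuran dichloride F1 (from attack at C6) and the tetrahydrofuran chloro silyl ether F2 (from attack at C12). Each is returned to oxonium triflate 11 by silver‑assisted chloride abstraction with participation of the ring oxygen (AgOTf, 2,6‑di‑tert‑butyl‑4‑methylpyridine, CH2Cl2, −40 °C), the known way of making Laurencia‑type oxonium ions from halo ethers. The ion is then quenched again with Bu4NCl. This fallback comes back to the route at 13; it raises throughput by recycling but does not change the intrinsic site selectivity.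

Step 4 (mismatched double diastereoselection). The fallback sets out from 6. Matched allylboration with (+)‑Ipc2B(allyl) gives the anti‑chlorohydrin (4R,5S,7E,10E)‑5‑chlorotrideca‑1,7,10‑trien‑4‑ol F3. Mitsunobu inversion (4‑nitrobenzoic acid, PPh3, DIAD, toluene, 0 °C) then gives the (4S) 4‑nitrobenzoate F4. Mild methanolysis (K2CO3, MeOH, 0 °C) brings the sequence back to the route at 7.

Step 9 (Z/E ratio and conversion of the enyne cross‑metathesis). The fallback sets out from 14. Oxidative cleavage of the allyl group (OsO4 (2 mol%), NaIO4, 2,6‑lutidine, dioxane/H2O) gives the oxocanyl acetaldehyde F5. Z‑selective Peterson olefination with lithiated 1,3‑bis(triisopropylsilyl)propyne (n‑BuLi, THF, −78 °C) gives the (Z)‑triisopropylsilyl enyne F6. Bu4NF/AcOH then removes both silyl groups, and the sequence comes back to the route at 17.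

**Further compounds**
F1 | step 7 | {[(2R,3S,5R)‑2‑[(2S,3R)‑2,3‑dichlorohex‑5‑en‑1‑yl]‑5‑{(1S)‑1‑[(trimethylsilyl)oxy]propyl}oxolan‑3‑yl]oxy}(tert‑butyl)dimethylsilane | C=CC[C@@H](Cl)[C@@H](Cl)C[C@H]1O[C@@H]([C@@H](O[Si](C)(C)C)CC)C[C@@H]1O[Si](C)(C)C(C)(C)C
F2 | step 7 | tert‑butyl{[(1S,3S,4S)‑3‑chloro‑1‑[(2R,4S,5S)‑4‑chloro‑5‑(prop‑2‑en‑1‑yl)oxolan‑2‑yl]‑4‑[(trimethylsilyl)oxy]hexyl]oxy}dimethylsilane | C=CC[C@@H]1O[C@H](C[C@@H]1Cl)[C@@H](O[Si](C)(C)C(C)(C)C)C[C@H](Cl)[C@@H](O[Si](C)(C)C)CC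
F3 | step 4 | (4R,5S,7E,10E)‑5‑chlorotrideca‑1,7,10‑trien‑4‑ol | C=CC[C@@H](O)[C@@H](Cl)C/C=C/C/C=C/CC
F4 | step 4 | (4S,5S,7E,10E)‑5‑chlorotrideca‑1,7,10‑trien‑4‑yl 4‑nitrobenzoate | C=CC[C@H](OC(=O)c1ccc(cc1)[N+](=O)[O-])[C@@H](Cl)C/C=C/C/C=C/CC
F5 | step 9 | 2‑[(2S,3S,5S,6S,8R)‑8‑[(1R)‑1‑bromopropyl]‑6‑{[tert‑butyl(dimethyl)silyl]oxy}‑3,5‑dichlorooxocan‑2‑yl]acetaldehyde | O=CC[C@@H]1O[C@@H]([C@H](Br)CC)C[C@H](O[Si](C)(C)C(C)(C)C)[C@@H](Cl)C[C@@H]1Cl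
F6 | step 9 | tert‑butyl({(2R,4S,5S,7S,8S)‑2‑[(1R)‑1‑bromopropyl]‑5,7‑dichloro‑8‑[(2Z)‑5‑(triisopropylsilyl)pent‑2‑en‑4‑yn‑1‑yl]oxocan‑4‑yl}oxy)dimethylsilane | CC(C)[Si](C(C)C)(C(C)C)C#C/C=C\C[C@@H]1O[C@@H]([C@H](Br)CC)C[C@H](O[Si](C)(C)C(C)(C)C)[C@@H](Cl)C[C@@H]1Cl
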